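The constants describe two catalytic rounds that share one catalyst and one reagent: starting material feeds one, second substrate the other.

    second substrate + free catalyst ⇌ catalyst intermediate B (K1 = 5.9 /M, k1 = 650 /M/h)
    reagent + catalyst intermediate B → free catalyst + second product (k2 = 21 /M/h)
    free catalyst + added ligand ⇌ idle complex (K3 = 24 /M, k3 = 13 /M/h)
    starting material + free catalyst ⇌ catalyst intermediate A (K4 = 19 /M, k4 = 540 /M/h)
    reagent + catalyst intermediate A → free catalyst + target (k5 = 6.6 /M/h)

all flasks: starting material 0.40 M; second substrate 0.400 M; free catalyst 44 mM; added ligand 28 mM; time 6.0 h
- teal: reagent 0.400 M
- red: reagent 0.200 M

1. which of these there is most of at the end, counted by the starting material in it, teal (target / catalyst intermediate A / starting material)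
2. which of these there is most of at the end, counted by the starting material in it, red (target / catalyst intermediate A / starting material)
3. how much there is at the end of the one of these that leads, in percent of the starting material charged: teal
4. how much there is at the end of the one of these that leads, in percent of the starting material charged: red

With the whole catalyst as intermediate A, [reagent] would fall pseudo-first-order with a half-life of 2.39 h; with the whole catalyst as intermediate B, 0.750 h. The real flask has its catalyst divided among its forms, and the weights below place it against these two extremes. In teal, the way back from intermediate A runs at 28.4 /h, faster than reagent takes it at 2.64 /h, and the way back from intermediate B runs at 110 /h, faster than the 8.40 /h of its reaction with reagent, so this reckoning keeps both near equilibrium with free catalyst. Free catalyst meets added ligand at 0.364 /h and second substrate at 260 /h, so this reckoning leaves out the idle complex. It also holds both substrates at their charges, which weights intermediate A by 7.60 and intermediate B by 2.36 against one for free catalyst.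

Reagent then falls with the constant 0.400 /h. That gives 1.73 h as the reagent half-life, the time in which both rounds together halve the free reagent. It is shorter than the first extreme and longer than the second. In this reckoning the reagent charge does not enter it, so teal and red share it. The run lasts 3.47 half-lives, leaving 9.05% of the reagent. Of the spent reagent, 50.3% goes to target. Reagent is the limiting reagent, its teal charge being less than the two substrates together. Target reaches 45.7% of the starting material charged in teal and 22.9% in red, and intermediate A holds 7.63% of that charge in this reckoning. So teal is led by starting material at 46.6%, and red by starting material at 69.5%.

The forecast also names starting material in teal and starting material in red, at 51% and 71.5%, higher than this reckoning in each flask , holding that “the target cannot pass about half the reagent charge”.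

Teal ends with starting material leading at 50.4%, and red with starting material at 71.4%. Teal keeps 11% of its reagent, less than the 50% of its starting material, and red keeps 10% of its reagent. In a neighbour of teal charged with 0.011 M of free catalyst, the weights stand and the reagent half-life stretches to 6.93 h, which puts the reagent left at 54.9%. That neighbour ends with 57% of its reagent.

The constants are assumed, and the outcome is calculated.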